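## Retrosynthetic overview

- The C10 angelate and the C6 4-hydroxybenzoate are removed last. The C8=C9 alkene with the C10 carbinol goes back to a C10 ketone, and the C6 carbinol to a C6 ketone. This leads to a trans-fused 4-hydroxybicyclo[5.3.0]decane-6,10-dione.
- The strategy rests on one feature of the seven-membered ring. C6 and C10 both bear oxygen, each is bonded to one end of the fusion bond C1–C5, and they are tied together on the far side by C7–C8(CH3)–C9. An added C6–C10 bond therefore turns this ring into a cyclobutane C1–C5–C6–C10 that carries a cis-1,2-diol and sits between two cyclopentanes.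
- That 5-4-5 tricycle is the [2+2] photoadduct of 3-methylcyclopent-2-enone (C1–C5, carbonyl = C4) and the mirror-symmetric 4-methyl-1,2-bis(trimethylsilyloxy)cyclopentene (C6–C10). The isopropyl group and the C4 hydroxyl are installed on the rigid tricycle.
- Ring order: the two five-membered rings come first (one bought, one by acyloin closure), then the cyclobutane by photocycloaddition, then the seven-membered ring by glycol fission of C6–C10.

Key step: step 2

**Numbering and faces.** Daucane numbering is used throughout:
- C1 is the methyl-bearing fusion carbon; C2 and C3 are ring methylenes.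
- C4 is the isopropyl carbinol carbon; C5 is the fusion CH.
- C6 is the aroyloxy carbon; C7 is a methylene.
- C8 is the methyl-bearing alkene carbon; C9 is the alkene CH.
- C10 is the angeloyloxy carbon.

β is the face that carries the C1 methyl group and α is the other face. The target is (1S,4R,5S,6S,10R): C1-CH3 β, C4-OH β, C5-H α, C6-O α, C10-O α.

**Mixtures carried.** Compounds 4–11 are carried as cis-anti-cis/cis-syn-cis mixtures. Compounds 4–19 are carried as C8 epimers. All of these converge by step 14.

**Assumption.** The sense of induction of the prolinol-derived Lewis acid on 3 is taken from the usual carbonyl-binding model. If it proves opposite, the catalyst from the equally available (R)-amino alcohol is used.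

## Route

Step 1
Reactants: 1 dimethyl 3-methylglutarate
Product: 2 4-methyl-1,2-bis(trimethylsilyloxy)cyclopent-1-ene
Conditions: Na dispersion (4.4 equiv), Me3SiCl (4.5 equiv), toluene, reflux; filtration under argon, distillation
Reagents that add atoms: chlorotrimethylsilane, C[Si](C)(C)Cl
Why: Acyloin condensation in its Rühlmann form: sodium couples the two ester carbonyls reductively to the five-membered enediolate, which Me3SiCl traps as it forms while also removing methoxide, so that Dieckmann closure cannot compete; the methyl-bearing carbon lies on the mirror plane, so 2 is achiral.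

Step 2
Reactants: 2 4-methyl-1,2-bis(trimethylsilyloxy)cyclopent-1-ene (excess); 3 3-methylcyclopent-2-en-1-one
Product: 4 tricyclic photoadduct ketone, 1,4-dimethyl-2,6-bis(trimethylsilyloxy)tricyclo[5.3.0.0(2,6)]decan-8-one (daucane C1 S; C4 ketone; C1-CH3 and C5-H cis; Me3SiO on C6 and C10 cis; cis-anti-cis isomer drawn, C8 open)
Conditions: oxazaborolidine from (S)-α,α-bis(3,5-dimethylphenyl)prolinol and 2,4,6-trifluorophenylboronic acid (50 mol%), AlBr3 (50 mol%), CH2Cl2, −75 °C, hν (366 nm); Et3N quench at −75 °C, Et3N-deactivated silica
Reagents that add atoms: none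
Why: Proposed new method: binding of the C4 carbonyl oxygen of 3 to the AlBr3-activated oxazaborolidine moves the enone absorption to longer wavelength, so that 366 nm light excites mainly the bound enone, which crosses to its triplet, attacks the electron-rich C6=C10 bond of 2 and gives a 1,4-diradical that recombines after spin inversion. The closest known reaction types are the racemic [2+2] photocycloaddition of cyclopentenones with 1,2-bis(trimethylsilyloxy)cycloalkenes and the enantioselective intermolecular [2+2] photocycloaddition of cyclic enones with simple alkenes under this class of chiral Lewis acid; their combination on a silyl enediol ether has not been shown. One ring is closed, the cyclobutane C1–C5–C6–C10, by stepwise radical addition and radical recombination that forms C5–C6 and C1–C10, and a five-membered enone and a five-membered alkene allow only cis fusion on both sides. C1 is set by the catalyst, whose aryl groups cover one face of C1=C5 so that 2 adds to the Si face of C1 (leading to 1S), and C5 follows from the cis fusion, while C6, C8 and C10 need no control because all three become sp2 later. The mirror symmetry of 2 removes any head-to-head or head-to-tail question, so enone face selectivity is the only selectivity required. Competing Mukaiyama–Michael addition is held back by the β,β-disubstitution of 3 and by the low temperature, and the cold amine quench protects the β-silyloxy ketone from desilylation and retro-aldol opening.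

Step 3
Reactants: 4 tricyclic photoadduct ketone
Product: 6 tricyclic C3=C4 enol triflate, via C3-lithium enolate 5 (not isolated)
Conditions: LiN(iPr)2 (1.15 equiv), THF, −78 °C; N-(5-chloropyridin-2-yl)bis(trifluoromethanesulfonimide) (Comins reagent), −78 → −40 °C
Reagents that add atoms: lithium diisopropylamide, CC(C)N([Li])C(C)C (Li of 5 only); N-(5-chloropyridin-2-yl)bis(trifluoromethanesulfonimide), FC(F)(F)S(=O)(=O)N(c1ccc(Cl)cn1)S(=O)(=O)C(F)(F)F
Why: Kinetic enolisation followed by O-sulfonylation (enol triflate synthesis): the amide base takes a proton from the open C3 methylene and not the cyclobutane methine C5–H, whose enolate would strain the four-membered ring and expel the C6 silyloxy group, and the pyridyl triflimide traps the enolate already at −78 °C before any proton exchange; no stereocentre is touched.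

Step 4
Reactants: 6 tricyclic C3=C4 enol triflate; 7 isopropylmagnesium chloride
Product: 8 tricyclic 4-isopropyl C3=C4 alkene (bis-Me3Si ether)
Conditions: Fe(acac)3 (10 mol%), 7 (1.8 equiv), THF/NMP, −30 → 0 °C
Reagents that add atoms: none
Why: Iron-catalysed Kumada-type cross-coupling of an alkenyl triflate with a secondary alkyl Grignard reagent, which is fast at low temperature, should not scramble the isopropyl group and leaves silyl ethers alone; C4 now carries all three carbon neighbours it has in the target.

Step 5
Reactants: 8 tricyclic 4-isopropyl C3=C4 alkene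
Product: 10 tricyclic 4β-hydroxy-4α-isopropyl bis-Me3Si ether, via C4 hydroperoxide 9 (not isolated)
Conditions: Mn(dpm)3 (20 mol%), PhSiH3 (2.5 equiv), O2 (1 atm, solution presaturated), iPrOH/CH2Cl2, 0 °C; then P(OEt)3, 0 °C → rt
Reagents that add atoms: dioxygen, O=O
Why: Mukaiyama hydration by metal-hydride hydrogen-atom transfer: the hydrogen atom goes to C3 to give the tertiary C4 radical (Markovnikov), O2 is taken up on the convex exo face shared by C1-CH3 and C5-H because the concave face is walled off by the cyclobutane and its substituents, which sets C4–O β (cis to C1-CH3), O2 saturation at 0 °C being used so that capture outruns cyclobutylcarbinyl opening, as it does for the 2-pinanyl radical in the autoxidation of pinane, and the phosphite then reduces the hydroperoxide without radical intermediates.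

Step 6
Reactants: 10 tricyclic 4β-hydroxy-4α-isopropyl bis-Me3Si ether
Product: 11 tricyclic 4β,6,10-triol (cis-cyclobutane-1,2-diol at C6/C10)
Conditions: K2CO3 (0.3 equiv), MeOH, 0 °C → rt
Reagents that add atoms: none
Why: Base-catalysed methanolysis of trimethylsilyl ethers, safe only at this stage because with C4 no longer a carbonyl the freed C6 cyclobutanol cannot open by a De Mayo-type retro-aldol cleavage of C5–C6.

Step 7
Reactants: 11 tricyclic 4β,6,10-triol
Product: 12 cis-fused (5β-H) 4β-hydroxydaucane-6,10-dione
Conditions: Pb(OAc)4 (1.05 equiv), CH2Cl2, −20 → 0 °C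
Reagents that add atoms: none
Why: Criegee glycol cleavage: the cis-1,2-diol on the four-membered ring readily forms the cyclic ester of tetravalent lead and its fragmentation releases the cyclobutane strain, cutting C6–C10 and unfolding the seven-membered ring; C1, C4 and C5 are untouched, so the fusion is still cis, and the syn and anti photoadduct series converge here.

Step 8
Reactants: 12 cis-fused 4β-hydroxydaucane-6,10-dione
Product: 13 trans-fused (5α-H) 4β-hydroxydaucane-6,10-dione
Conditions: DBU (0.3 equiv), toluene, rt
Reagents that add atoms: none
Why: Base-catalysed epimerisation through the C5=C6 enolate under thermodynamic control: in the trans-fused isomer C6 leaves the face occupied by the bulky C4 isopropyl group and comes cis to the C4 hydroxyl, which hydrogen-bonds to C6=O in the non-polar solvent, in line with the usual drift of cis-fused angular-methyl bicyclo[5.3.0]decanones obtained by such cleavages to the trans series; an amidine is used because alkoxides would deprotonate C4-OH and start retro-aldol cleavage, and recovered 12 is resubmitted.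

Step 9
Reactants: 13 trans-fused 4β-hydroxydaucane-6,10-dione
Product: 14 4β,6α-dihydroxy-5α-H-daucan-10-one
Conditions: Me4NBH(OAc)3 (5 equiv), MeCN/AcOH (1:1), −20 °C; aqueous Rochelle salt work-up
Reagents that add atoms: none
Why: Evans–Saksena hydroxyl-directed reduction: C4-OH exchanges an acetate on boron and the hydride is then handed over intramolecularly to the β face of C6=O, the face on which C4–O lies, giving the 6α-alcohol (anti to C4-OH, cis to C5-H); the reagent does not reduce a ketone to which it is not tethered, so the hindered C10 ketone stays.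

Step 10
Reactants: 15 4-hydroxybenzoic acid
Product: 16 tert-butyldimethylsilyl 4-(tert-butyldimethylsilyloxy)benzoate
Conditions: TBSCl (2.5 equiv), imidazole (5 equiv), DMF, rt
Reagents that add atoms: tert-butyldimethylsilyl chloride, CC(C)(C)[Si](C)(C)Cl
Why: Imidazole-promoted silylation caps both the phenol and the carboxylic acid in one operation.

Step 11
Reactants: 16 tert-butyldimethylsilyl 4-(tert-butyldimethylsilyloxy)benzoate
Product: 17 4-(tert-butyldimethylsilyloxy)benzoic acid
Conditions: AcOH/THF/H2O (3:1:1), rt
Reagents that add atoms: none
Why: Selective hydrolysis: a silyl ester is cleaved by mild aqueous acid far faster than an aryl tert-butyldimethylsilyl ether.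

Step 12
Reactants: 14 4β,6α-dihydroxy-5α-H-daucan-10-one; 17 4-(tert-butyldimethylsilyloxy)benzoic acid
Product: 18 6α-[4-(tert-butyldimethylsilyloxy)benzoyloxy]-4β-hydroxydaucan-10-one
Conditions: 17 (1.5 equiv), EDC·HCl, DMAP, CH2Cl2, rt
Reagents that add atoms: none
Why: Steglich-type carbodiimide esterification: only the secondary C6-OH is acylated because the tertiary C4-OH next to the isopropyl group is inert, a transannular C6–O/C10 hemiketal is no sink since it would contain a trans-fused bicyclo[3.3.0] unit, and C6 keeps its configuration because its C–O bond is not broken.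

Step 13
Reactants: 18 6α-aroyloxy-4β-hydroxydaucan-10-one
Product: 19 C9=C10 trimethylsilyl enol ether with 4β-OSiMe3
Conditions: Me3SiOTf (3 equiv), Et3N (5 equiv), CH2Cl2, 0 °C → rt
Reagents that add atoms: trimethylsilyl trifluoromethanesulfonate, C[Si](C)(C)OS(=O)(=O)C(F)(F)F
Why: Soft enolisation and O-silylation: the C10 ketone can enolise only toward C9 because C1 is quaternary, so a single silyl enol ether results, and the same reagent caps the tertiary C4-OH without disturbing the ester or the aryl silyl ether.

Step 14
Reactants: 19 C9=C10 trimethylsilyl enol ether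
Product: 20 6α-aroyloxy-4β-trimethylsilyloxydauc-8-en-10-one
Conditions: Pd(OAc)2 (1.1 equiv), MeCN, rt → 40 °C
Reagents that add atoms: none
Why: Saegusa–Ito oxidation: the silyl enol ether is converted into an oxa-π-allyl complex of divalent palladium whose syn β-hydride elimination of C8–H gives the C8=C9 enone and zerovalent palladium; the metal can sit on either face of C9, so both C8 epimers converge, and the weakly acidic medium avoids C7 deprotonation and loss of the C6 ester.

Step 15
Reactants: 20 6α-aroyloxy-4β-trimethylsilyloxydauc-8-en-10-one
Product: 21 10α-hydroxy-6α-aroyloxy-4β-trimethylsilyloxydauc-8-ene (10R)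
Conditions: (S)-3,3-diphenyl-1-methyltetrahydro-3H-pyrrolo[1,2-c][1,3,2]oxazaborole ((S)-Me-CBS, 0.5–1.0 equiv), catecholborane (2 equiv), toluene, −78 → −40 °C; MeOH, then pH 7 buffer
Reagents that add atoms: none
Why: Corey–Bakshi–Shibata reduction: the carbonyl oxygen binds the catalyst boron through the lone pair on the side of the small C9–H flank, away from quaternary C1, so the (S)-catalyst should deliver hydride to the β face of C10 (syn to C1-CH3) and give the 10α (10R) allylic alcohol against the intrinsic α-face preference; the reagent is 1,2-selective and non-basic, so the C6 ester is not lost through the C7 dienolate.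

Step 16
Reactants: 21 10α-hydroxy-6α-aroyloxy-4β-trimethylsilyloxydauc-8-ene; 22 angelic acid ((Z)-2-methylbut-2-enoic acid)
Product: 24 bis-silyl-protected target (10α-angelate), via angelic 2,4,6-trichlorobenzoic anhydride 23 (not isolated)
Conditions: 22 (3 equiv), 2,4,6-trichlorobenzoyl chloride (3 equiv), Et3N (3.5 equiv), toluene, rt; then 21, 75–80 °C, no DMAP
Reagents that add atoms: 2,4,6-trichlorobenzoyl chloride, O=C(Cl)c1c(Cl)cc(Cl)cc1Cl (atoms of 23 only)
Why: Yamaguchi esterification: the alcohol attacks the angeloyl carbonyl of the mixed anhydride because the aroyl carbonyl is shielded by two ortho chlorines, and omission of a nucleophilic catalyst avoids the addition–elimination that would isomerise the Z angelate to the tiglate; C10 keeps its configuration since its C–O bond is not broken.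

Step 17
Reactants: 24 bis-silyl-protected target
Product: 25 target CNP0273650.2
Conditions: HF·pyridine, pyridine/THF, 0 °C → rt
Reagents that add atoms: none
Why: Fluoride-mediated desilylation under buffered, weakly acidic conditions removes the aryl tert-butyldimethylsilyl ether and the tertiary trimethylsilyl ether together, without ester migration, ionisation of the allylic angelate or Z to E isomerisation.

## Compound list

1 | dimethyl 3-methylglutarate | COC(=O)CC(C)CC(=O)OC | starting material
2 | 4-methyl-1,2-bis(trimethylsilyloxy)cyclopent-1-ene | CC1CC(O[Si](C)(C)C)=C(O[Si](C)(C)C)C1 | intermediate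
3 | 3-methylcyclopent-2-en-1-one | CC1=CC(=O)CC1 | starting material
4 | tricyclic photoadduct ketone (cis-anti-cis drawn, C8 open) | C[Si](C)(C)O[C@@]13CC(C)C[C@@]3(O[Si](C)(C)C)[C@H]2[C@]1(C)CCC2=O | intermediate
5 | C3-lithium enolate of 4 | C[Si](C)(C)O[C@@]13CC(C)C[C@@]3(O[Si](C)(C)C)[C@H]2[C@]1(C)CC=C2O[Li] | intermediate
6 | tricyclic C3=C4 enol triflate | C[Si](C)(C)O[C@@]13CC(C)C[C@@]3(O[Si](C)(C)C)[C@H]2[C@]1(C)CC=C2OS(=O)(=O)C(F)(F)F | intermediate
7 | isopropylmagnesium chloride | CC(C)[Mg]Cl | starting material
8 | tricyclic 4-isopropyl C3=C4 alkene | C[Si](C)(C)O[C@@]13CC(C)C[C@@]3(O[Si](C)(C)C)[C@H]2[C@]1(C)CC=C2C(C)C | intermediate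
9 | tricyclic C4 β-hydroperoxide | C[Si](C)(C)O[C@@]13CC(C)C[C@@]3(O[Si](C)(C)C)[C@H]2[C@]1(C)CC[C@@]2(OO)C(C)C | intermediate
10 | tricyclic 4β-hydroxy-4α-isopropyl bis-Me3Si ether | C[Si](C)(C)O[C@@]13CC(C)C[C@@]3(O[Si](C)(C)C)[C@H]2[C@]1(C)CC[C@@]2(O)C(C)C | intermediate
11 | tricyclic 4β,6,10-triol | O[C@@]13CC(C)C[C@@]3(O)[C@H]2[C@]1(C)CC[C@@]2(O)C(C)C | intermediate
12 | cis-fused (5β-H) 4β-hydroxydaucane-6,10-dione | O=C1CC(C)CC(=O)[C@H]2[C@]1(C)CC[C@@]2(O)C(C)C | intermediate
13 | trans-fused (5α-H) 4β-hydroxydaucane-6,10-dione | O=C1CC(C)CC(=O)[C@@H]2[C@]1(C)CC[C@@]2(O)C(C)C | intermediate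
14 | 4β,6α-dihydroxy-5α-H-daucan-10-one | O=C1CC(C)C[C@H](O)[C@@H]2[C@]1(C)CC[C@@]2(O)C(C)C | intermediate
15 | 4-hydroxybenzoic acid | O=C(O)c1ccc(O)cc1 | starting material
16 | tert-butyldimethylsilyl 4-(tert-butyldimethylsilyloxy)benzoate | CC(C)(C)[Si](C)(C)Oc1ccc(cc1)C(=O)O[Si](C)(C)C(C)(C)C | intermediate
17 | 4-(tert-butyldimethylsilyloxy)benzoic acid | CC(C)(C)[Si](C)(C)Oc1ccc(C(=O)O)cc1 | intermediate
18 | 6α-[4-(tert-butyldimethylsilyloxy)benzoyloxy]-4β-hydroxydaucan-10-one | O=C1CC(C)C[C@H](OC(=O)c2ccc(O[Si](C)(C)C(C)(C)C)cc2)[C@@H]2[C@]1(C)CC[C@@]2(O)C(C)C | intermediate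
19 | C9=C10 trimethylsilyl enol ether, 4β-OSiMe3 | C[Si](C)(C)OC1=CC(C)C[C@H](OC(=O)c2ccc(O[Si](C)(C)C(C)(C)C)cc2)[C@@H]2[C@]1(C)CC[C@@]2(O[Si](C)(C)C)C(C)C | intermediate
20 | 6α-aroyloxy-4β-trimethylsilyloxydauc-8-en-10-one | O=C1C=C(C)C[C@H](OC(=O)c2ccc(O[Si](C)(C)C(C)(C)C)cc2)[C@@H]2[C@]1(C)CC[C@@]2(O[Si](C)(C)C)C(C)C | intermediate
21 | 10α-hydroxy-6α-aroyloxy-4β-trimethylsilyloxydauc-8-ene | O[C@@H]1C=C(C)C[C@H](OC(=O)c2ccc(O[Si](C)(C)C(C)(C)C)cc2)[C@@H]2[C@]1(C)CC[C@@]2(O[Si](C)(C)C)C(C)C | intermediate
22 | angelic acid, (Z)-2-methylbut-2-enoic acid | C/C=C(/C)C(=O)O | starting material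
23 | angelic 2,4,6-trichlorobenzoic anhydride | C/C=C(/C)C(=O)OC(=O)c1c(Cl)cc(Cl)cc1Cl | intermediate
24 | bis-silyl-protected target | C/C=C(/C)C(=O)O[C@@H]1C=C(C)C[C@H](OC(=O)c2ccc(O[Si](C)(C)C(C)(C)C)cc2)[C@@H]2[C@]1(C)CC[C@@]2(O[Si](C)(C)C)C(C)C | intermediate
25 | CNP0273650.2, (1S,4R,5S,6S,10R)-10-angeloyloxy-4-hydroxy-6-(4-hydroxybenzoyloxy)dauc-8-ene | C/C=C(/C)C(=O)O[C@@H]1C=C(C)C[C@H](OC(=O)c2ccc(O)cc2)[C@@H]2[C@]1(C)CC[C@@]2(O)C(C)C | target

## Step count and risks

Total step count: 17.
Longest linear sequence: 15 (steps 1–9 and 12–17).

**Step 2.**
- What may go wrong: the strong Lewis acid may strip or transfer the silyl groups of 2 or of the adduct, which would be followed by retro-aldol opening of the cyclobutane. Polar conjugate addition, or electron transfer from the very electron-rich alkene to the excited complex, may outrun the cycloaddition. Face discrimination on the small five-membered enone may be poor.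
- Fallback, from 2 and 3 back to 4: the Lewis acid is left out and 3 is irradiated directly with excess 2 (Pyrex-filtered medium-pressure mercury lamp, pentane or CH2Cl2, −20 °C or below). This is the established racemic photocycloaddition of cyclopentenones with bis(silyloxy)cycloalkenes.
- It should give 4 together with the mirror-image photoadduct F1. After silica chromatography to simplify the isomer set, the enantiomers are separated by preparative supercritical-fluid chromatography on a polysaccharide carbamate chiral phase. The route is re-entered at 4.

**Step 5.**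
- What may go wrong: β-scission of the C5–C6 bond of the C4 radical (cyclobutylcarbinyl opening) may compete with oxygen capture. It is helped by strain release and by silyloxy stabilisation of the resulting C6 radical.
- Fallback, from 8 back to 10: the oxygen is brought in by polar chemistry. Dimethyldioxirane (acetone, 0 °C, neutral) should epoxidise the trisubstituted alkene on the same convex face to give the exo 3β,4β-epoxide F2.
- LiEt3BH (THF, 0 °C → reflux) then opens it by hydride attack at the secondary apex carbon C3. This leaves the tertiary 4β-alkoxide and, after work-up, 10, with no radical ever placed next to the cyclobutane.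

**Step 15.**
- What may go wrong: the reduction may be slow, or the facial selectivity poor, because the intrinsic preference for attack anti to the C1 methyl group opposes the catalyst at a neopentyl carbonyl.
- Fallback, from 20 back to 24: the substrate bias is accepted and then inverted. Luche reduction (NaBH4, CeCl3·7H2O, MeOH, −78 °C) should give the 10β-alcohol F3.
- Mitsunobu esterification of F3 with angelic acid 22 (PPh3, diisopropyl azodicarboxylate, toluene, 0 °C → rt) displaces the activated oxygen with inversion. This installs the 10α-angelate directly, replaces step 16 as well, and rejoins the route at 24.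

## Further compounds

F1 | step 2 | enantiomer of photoadduct 4 | C[Si](C)(C)O[C@]13CC(C)C[C@]3(O[Si](C)(C)C)[C@@H]2[C@@]1(C)CCC2=O
F2 | step 5 | exo 3β,4β-epoxide of alkene 8 | C[Si](C)(C)O[C@@]13CC(C)C[C@@]3(O[Si](C)(C)C)[C@H]2[C@]1(C)C[C@@H]4O[C@]24C(C)C
F3 | step 15 | 10β-alcohol (C10 epimer of 21) | O[C@H]1C=C(C)C[C@H](OC(=O)c2ccc(O[Si](C)(C)C(C)(C)C)cc2)[C@@H]2[C@]1(C)CC[C@@]2(O[Si](C)(C)C)C(C)C
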